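Intermediate A leaves by its own step to intermediate B at 0.042 s⁻¹, faster than it reacts with partner even at the starting [partner], where that exit runs at 0.0131 s⁻¹. So [partner] is the concentration to watch in this flask.

substrate 29 mM (in portions, 2); partner 43.5 mM; time 5.0 h; the portions of substrate follow each other after 3.0 s, the first at the start

    intermediate B ⇌ intermediate C (K1 = 2.7, k1 = 0.27 s⁻¹)
    intermediate A → intermediate B (k2 = 0.042 s⁻¹)
    partner + intermediate A → target (k3 = 0.30 M⁻¹ s⁻¹)
    substrate + partner ⇌ intermediate A (K4 = 86 M⁻¹, k4 = 1.1 M⁻¹ s⁻¹)
    substrate ⇌ dormant form (K5 = 2.1, k5 = 0.023 s⁻¹)

- which holds at 5.0 h: what has brought the reaction to rest, or that it has not come to rest (forward and back rates have come level / it is still moving / the partner has run out first / all of the substrate has reacted)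
- how much of the substrate has reacted by 5.0 h
- how much target there is at 5.0 h, in percent of the substrate charged
- how much intermediate C there is at 5.0 h, in percent of the substrate charged
- how much intermediate B there is at 5.0 h, in percent of the substrate charged

- the reaction counts as stopped when no species that holds the substrate changes by six tenths of a point or more over the second half of the time
- run time (flask): 5.0 h

Take the main line first: substrate and partner give intermediate A, and A with a second partner gives target. At two partner per target, the charges allow 75.0% of target. Now add the step from A to intermediate B. Both exits are first order in A, the one to target being pseudo-first-order at a given [partner], so [A] cancels from their ratio. Call the crossover partner the [partner] at which the two exits run level, the rate constant of the step to intermediate B over that of the step to target: 140 mM. The selectivity for target is then [partner] over [partner] plus this crossover.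

The flask starts below the crossover and [partner] falls, so a mean is needed. Each substrate takes one partner on entering, which gives a first mean of 29.0 mM and a share of 17.2%. Target costs further partner, so the reckoned end is 9.52 mM, the mean 26.5 mM, and target 15.9%.

Now add the dormant form. It exchanges with a forward half-life of 0.50 min, and at balance the free fraction of the pool is 32.3%. Even at the reckoned end [partner], the forward step of substrate with partner drains the pool with a reckoned time constant of 4.93 min, far shorter than the run, and 100% has reacted. The forward half-life of the exchange is shorter than that time constant. The reckoning still holds 9.52 mM of partner when that much has reacted, so in it the substrate is what comes to an end. In this reckoning the dormant form delays the flow and does not enter the share, which is reckoned per substrate reacted. Last, intermediates B and C relax with a time constant of 2.70 s, shorter than the run, and the flow not going to target divides by their balance: 61.4% intermediate C and 22.7% intermediate B.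

The forecast reads: all of the substrate has reacted, with 100% reacted, 15.5% target, 61.7% intermediate C and 22.8% intermediate B. Its ground for the target: “The split at A depends only on” the rate of the partner route against the step to intermediate B. Its target stands slightly below the reckoning here.

The simulated flask ends thus: all of the substrate has reacted, with 100% reacted, 14.3% target, 62.5% intermediate C and 23.2% intermediate B. Of its partner, 24% remains at 5.00 h, which is 10.4 mM, so the mean is 26.9 mM and the crossover gives a share of 16.1%. The neighbour flask charged with 170 mM of partner keeps 74% of it, so its mean of 148 mM lies above the crossover. The crossover gives that flask a share of 51.4%, and it holds 50.1% target.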